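**Retrosynthetic overview**

- Feature: in the ten-membered carbocycle (ring atoms C1–C10: C1(H)=C10(Me), C4(Me)–C5 oxirane, C6–OH, C7–iPr, C8–O-aroyl, C9H2) the unit C8(O)–C9H2–C10(Me)=C1(H) is an E homoallylic alcohol, the reductive adduct of a terminal C8–C9 oxirane and a methyl-capped C10≡C1 alkyne.
- Disconnections, in order: the C8 ester (acylation), the C4–C5 oxirane (epoxidation of the 4Z alkene directed by C6–OH), then the C9–C10 ring bond (nickel-mediated reductive alkyne–epoxide macrocyclization).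
- The open-chain (Z)-enyne epoxide comes from an Evans syn aldol (C6, C7) of an N-isovaleryl oxazolidinone with a (Z)-enal, homologation to a chloromethyl ketone, 1,3-syn reduction (C8) and oxirane closure.
- The (Z)-enal (C10-methyl through C6) comes from hexa-1,5-diyne by C-methylation, carboxylation and syn addition of a methylcuprate.
- Ring order: the C8–C9 oxirane (made, then consumed), the ten-membered carbocycle, and last the C4–C5 oxirane.

Key step: step 13

Remark: ring atoms keep the numbering above throughout; the target has the oxirane oxygen trans to the C6 hydroxyl on the ring (threo), whereas VO(acac)2/t-BuOOH delivers cis in eight- and nine-membered (Z)-cycloalk-2-enols, so the last step uses Ti(OiPr)4/t-BuOOH, which accepts the wider O–C6–C5=C4 angle of the threo transition state.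

**Route**

Step 1
Reactants: 1 hexa-1,5-diyne
Product: 3 hepta-1,5-diyne, via lithium hexa-1,5-diyn-1-ide 2 (not isolated)
Conditions: 1 (3 equiv), n-BuLi (1 equiv), THF, −78 °C; MeI, −78 °C to rt; fractional distillation, excess 1 recovered
Reagents that add atoms: iodomethane, CI
Why: Monodeprotonation of a terminal alkyne and SN2 C-methylation of the acetylide, run with the diyne in excess so that double methylation stays low and the volatile hydrocarbons can be separated by distillation.

Step 2
Reactants: 3 hepta-1,5-diyne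
Product: 5 methyl octa-2,6-diynoate, via lithium hepta-1,5-diyn-1-ide 4 (not isolated)
Conditions: n-BuLi, THF, −78 °C; ClCO2Me, −78 to 0 °C
Reagents that add atoms: methyl chloroformate, COC(=O)Cl
Why: Acylation of a lithium acetylide with a chloroformate is the standard entry to 2-alkynoates, and the internal methyl alkyne carries no acidic hydrogen under these conditions.

Step 3
Reactants: 5 methyl octa-2,6-diynoate
Product: 7 methyl (2Z)-3-methyloct-2-en-6-ynoate, via alkenylcuprate 6 (not isolated)
Conditions: Me2CuLi (from MeLi and CuI), THF, −78 °C; MeOH at −78 °C, then aq NH4Cl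
Reagents that add atoms: lithium dimethylcuprate, [Li+].C[Cu-]C
Why: Conjugate syn carbocupration of the ynoate places methyl and copper cis, and protonation of 6 at −78 °C with retention leaves the chain cis to the ester (2Z), while the unactivated C6≡C7 alkyne does not react.

Step 4
Reactants: 7 methyl (2Z)-3-methyloct-2-en-6-ynoate
Product: 8 (2Z)-3-methyloct-2-en-6-yn-1-ol
Conditions: i-Bu2AlH, CH2Cl2, −78 °C; aq KNaC4H4O6
Reagents that add atoms: none
Why: 1,2-Reduction of the enoate with i-Bu2AlH gives the allylic alcohol without changing the alkene geometry or touching the alkyne.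

Step 5
Reactants: 8 (2Z)-3-methyloct-2-en-6-yn-1-ol
Product: 9 (2Z)-3-methyloct-2-en-6-ynal
Conditions: Dess–Martin periodinane, NaHCO3, CH2Cl2, 0 °C; used at once
Reagents that add atoms: none
Why: Dess–Martin oxidation under bicarbonate buffering is fast and neutral, which limits Z to E isomerisation of the enal, and the aldehyde is carried on without storage.

Step 6
Reactants: 10 (S)-4-benzyloxazolidin-2-one; 11 3-methylbutanoyl chloride (isovaleryl chloride)
Product: 13 (4S)-4-benzyl-3-(3-methylbutanoyl)oxazolidin-2-one, via lithium oxazolidinide 12 (not isolated)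
Conditions: n-BuLi, THF, −78 °C; 11, −78 to 0 °C
Reagents that add atoms: none
Why: N-Acylation of the lithiated oxazolidinone with an acid chloride is the standard preparation of Evans imides.

Step 7
Reactants: 13 (4S)-4-benzyl-3-(3-methylbutanoyl)oxazolidin-2-one; 9 (2Z)-3-methyloct-2-en-6-ynal
Product: 16 (4S)-4-benzyl-3-[(2S,3R,4Z)-3-hydroxy-5-methyl-2-(propan-2-yl)dec-4-en-8-ynoyl]oxazolidin-2-one, via boron enolate 14 (not isolated), via boron aldolate 15 (not isolated)
Conditions: Bu2BOTf, i-Pr2NEt, CH2Cl2, 0 °C; 9, −78 to 0 °C; pH 7 buffer, MeOH, H2O2, 0 °C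
Reagents that add atoms: none
Why: Evans syn aldol reaction, in which the (Z)-boron enolate 14 reacts through a closed chair transition state on the face away from the benzyl group, so that ring C7 (2S, isopropyl) and ring C6 (3R, hydroxyl) are set syn with the absolute sense fixed by the (S)-auxiliary.

Step 8
Reactants: 16 (4S)-4-benzyl-3-[(2S,3R,4Z)-3-hydroxy-5-methyl-2-(propan-2-yl)dec-4-en-8-ynoyl]oxazolidin-2-one
Product: 17 (2S,3R,4Z)-3-hydroxy-N-methoxy-N,5-dimethyl-2-(propan-2-yl)dec-4-en-8-ynamide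
Conditions: MeNH(OMe)·HCl, Me3Al, CH2Cl2, −20 to 0 °C; aq KNaC4H4O6
Reagents that add atoms: N,O-dimethylhydroxylamine hydrochloride, CNOC.Cl
Why: Aluminium-amide transamination of a syn-aldol imide, in which the free C6 hydroxyl binds aluminium and steers the amide to the exocyclic carbonyl, gives the Weinreb amide and returns the auxiliary without epimerisation at C7.

Step 9
Reactants: 17 (2S,3R,4Z)-3-hydroxy-N-methoxy-N,5-dimethyl-2-(propan-2-yl)dec-4-en-8-ynamide
Product: 19 (3S,4R,5Z)-1-chloro-4-hydroxy-6-methyl-3-(propan-2-yl)undec-5-en-9-yn-2-one, via dilithium hemiaminal adduct 18 (not isolated)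
Conditions: ICH2Cl, MeLi·LiBr (excess), THF, −78 °C; aq NH4Cl at −78 °C
Reagents that add atoms: chloroiodomethane, ClCI
Why: Chloromethyllithium, made by iodine–lithium exchange in the presence of the substrate, adds once to the N-methoxy-N-methyl amide (homologation of a Weinreb amide to an α-chloro ketone) because the chelated adduct 18 survives until the cold quench, and the C6 alkoxide only consumes one extra equivalent of base.

Step 10
Reactants: 19 (3S,4R,5Z)-1-chloro-4-hydroxy-6-methyl-3-(propan-2-yl)undec-5-en-9-yn-2-one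
Product: 21 (2R,3S,4R,5Z)-1-chloro-6-methyl-3-(propan-2-yl)undec-5-en-9-yne-2,4-diol, via boron chelate 20 (not isolated)
Conditions: Et2BOMe, THF/MeOH (4:1), −78 °C; NaBH4, −78 °C; AcOH, then evaporation from MeOH
Reagents that add atoms: none
Why: Narasaka–Prasad reduction, in which hydride adds axially to the six-membered boron chelate 20 and anti to the axial C7 isopropyl group, so that the new C8 carbinol is 1,3-syn to the C6 hydroxyl (all-syn C6–C7–C8 triad).

Step 11
Reactants: 21 (2R,3S,4R,5Z)-1-chloro-6-methyl-3-(propan-2-yl)undec-5-en-9-yne-2,4-diol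
Product: 22 (3S,4R,5Z)-2,6-dimethyl-3-[(2R)-oxiran-2-yl]undec-5-en-9-yn-4-ol
Conditions: K2CO3, MeOH, 0 °C to rt
Reagents that add atoms: none
Why: Intramolecular Williamson closure (3-exo-tet) of the chlorohydrin by the C8 alkoxide is much faster than attack of the hindered C6 alkoxide on C9, and C8 keeps its configuration because its C–O bond is not broken.

Step 12
Reactants: 22 (3S,4R,5Z)-2,6-dimethyl-3-[(2R)-oxiran-2-yl]undec-5-en-9-yn-4-ol
Product: 23 tert-butyl{[(3R,4R,5Z)-2,6-dimethyl-3-[(2R)-oxiran-2-yl]undec-5-en-9-yn-4-yl]oxy}dimethylsilane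
Conditions: TBSOTf, 2,6-lutidine, CH2Cl2, −78 °C
Reagents that add atoms: tert-butyldimethylsilyl trifluoromethanesulfonate, CC(C)(C)[Si](C)(C)OS(=O)(=O)C(F)(F)F
Why: Silylation of the hindered secondary alcohol with the silyl triflate and a hindered base at −78 °C is faster than Lewis-acid opening of the oxirane and removes the only acidic proton before the organometallic step.

Step 13
Reactants: 23 tert-butyl{[(3R,4R,5Z)-2,6-dimethyl-3-[(2R)-oxiran-2-yl]undec-5-en-9-yn-4-yl]oxy}dimethylsilane
Product: 25 (1S,3E,7Z,9R,10R)-9-[(tert-butyldimethylsilyl)oxy]-3,7-dimethyl-10-(propan-2-yl)cyclodeca-3,7-dien-1-ol, via diethylborinate 24 (not isolated)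
Conditions: Ni(cod)2 (30 mol %), PBu3 (60 mol %), Et3B (3 equiv), THF, rt to 45 °C, slow addition of 23 (final 0.005 M); aq NH4Cl
Reagents that add atoms: none
Why: Proposed new method: zerovalent nickel carrying PBu3 should open the monosubstituted oxirane at the unhindered C9 and, with the tethered alkyne, form an oxanickelacycle with C9 bound to C10 and nickel bound to C1 and to the C8 oxygen; Et3B then exchanges an ethyl group for the Ni–O bond, beta-hydride elimination releases ethene and C–H reductive elimination puts hydrogen on C1 cis to C9, so the syn addition fixes the E C1=C10 geometry and leaves the C8 oxygen as borinate 24. The closest known reactions are the Ni(cod)2/PBu3/Et3B reductive coupling of alkynes with terminal epoxides, in its intermolecular and five- and six-membered intramolecular forms, and the nickel-catalysed reductive macrocyclization of ynals; a ten-membered ring closure of this kind has no precedent. The carbocycle closes in the endo mode with respect to both partners (both oxirane carbons and both alkyne carbons become ring members), and no stereocentre is created because the C8–O bond is never broken. The step needs C9 to bond to C10 and not to C1, which would give a nine-membered ring with an exocyclic ethylidene; this should be favoured because nickel-mediated couplings form the new C–C bond at the alkyne carbon with the smaller substituent (methyl on C10 against the tether on C1) and because the exo metallacycle would span the more strained nine-membered ring. Closure is helped by the Z C4=C5 alkene and the contiguous C6–C8 substituents, which fold the chain, and by slow addition at high dilution, which suppresses intermolecular coupling.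

Step 14
Reactants: 25 (1S,3E,7Z,9R,10R)-9-[(tert-butyldimethylsilyl)oxy]-3,7-dimethyl-10-(propan-2-yl)cyclodeca-3,7-dien-1-ol; 26 3,4,5-trimethoxybenzoyl chloride
Product: 27 (1S,3E,7Z,9R,10R)-9-[(tert-butyldimethylsilyl)oxy]-3,7-dimethyl-10-(propan-2-yl)cyclodeca-3,7-dien-1-yl 3,4,5-trimethoxybenzoate
Conditions: Et3N, DMAP, CH2Cl2, 0 °C to rt
Reagents that add atoms: none
Why: DMAP-catalysed acylation of the only free hydroxyl (C8) with the aroyl chloride proceeds with retention at C8, the C6 oxygen being blocked as its silyl ether.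

Step 15
Reactants: 27 (1S,3E,7Z,9R,10R)-9-[(tert-butyldimethylsilyl)oxy]-3,7-dimethyl-10-(propan-2-yl)cyclodeca-3,7-dien-1-yl 3,4,5-trimethoxybenzoate
Product: 28 (1S,3E,7Z,9R,10S)-9-hydroxy-3,7-dimethyl-10-(propan-2-yl)cyclodeca-3,7-dien-1-yl 3,4,5-trimethoxybenzoate
Conditions: Bu4NF, AcOH (1:1), THF, 0 °C to rt
Reagents that add atoms: none
Why: Fluoride cleavage of the silyl ether, buffered with acetic acid so that the C6 alkoxide cannot trigger 1,3-migration of the aroyl group, frees the allylic hydroxyl needed to direct the epoxidation.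

Step 16
Reactants: 28 (1S,3E,7Z,9R,10S)-9-hydroxy-3,7-dimethyl-10-(propan-2-yl)cyclodeca-3,7-dien-1-yl 3,4,5-trimethoxybenzoate
Product: 29 target CNP0260213.6, (1(10)E,4S,5R,6S,7S,8S)-4,5-epoxy-6-hydroxygermacr-1(10)-en-8-yl 3,4,5-trimethoxybenzoate
Conditions: Ti(OiPr)4 (20 mol %), t-BuOOH (anhydrous, in decane), 4 Å molecular sieves, CH2Cl2, −20 °C
Reagents that add atoms: tert-butyl hydroperoxide, CC(C)(C)OO
Why: Titanium-alkoxide-directed epoxidation of a secondary allylic alcohol oxidises only the C4=C5 alkene whose C6–OH binds titanium (a peracid would attack the isolated C1=C10 alkene first), and 1,3-allylic strain between C6 and the cis C3 methylene should keep H6 in the alkene plane and the titanium-bound oxygen on the outer face opposite C7, so that oxygen is delivered there and C4 (S) and C5 (R) arise as the threo epoxy alcohol with the oxirane trans to the C6 hydroxyl on the ring.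

**Compound list**

1 | hexa-1,5-diyne | C#CCCC#C | starting material
2 | lithium hexa-1,5-diyn-1-ide | [Li]C#CCCC#C | intermediate
3 | hepta-1,5-diyne | C#CCCC#CC | intermediate
4 | lithium hepta-1,5-diyn-1-ide | [Li]C#CCCC#CC | intermediate
5 | methyl octa-2,6-diynoate | COC(=O)C#CCCC#CC | intermediate
6 | lithium methyl[(1E)-1-(methoxycarbonyl)-2-methylhept-1-en-5-yn-1-yl]cuprate (copper cis to the new methyl) | [Li+].C[Cu-]/C(C(=O)OC)=C(\C)CCC#CC | intermediate
7 | methyl (2Z)-3-methyloct-2-en-6-ynoate | CC#CCC/C(C)=C\C(=O)OC | intermediate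
8 | (2Z)-3-methyloct-2-en-6-yn-1-ol | CC#CCC/C(C)=C\CO | intermediate
9 | (2Z)-3-methyloct-2-en-6-ynal | CC#CCC/C(C)=C\C=O | intermediate
10 | (S)-4-benzyloxazolidin-2-one | O=C1N[C@@H](Cc2ccccc2)CO1 | starting material
11 | 3-methylbutanoyl chloride (isovaleryl chloride) | CC(C)CC(Cl)=O | starting material
12 | lithium (4S)-4-benzyl-2-oxooxazolidin-3-ide | [Li]N1[C@@H](Cc2ccccc2)COC1=O | intermediate
13 | (4S)-4-benzyl-3-(3-methylbutanoyl)oxazolidin-2-one | CC(C)CC(=O)N1[C@@H](Cc2ccccc2)COC1=O | intermediate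
14 | dibutylboron (Z)-enolate of 13 | CCCCB(CCCC)O/C(=C\C(C)C)N1[C@@H](Cc2ccccc2)COC1=O | intermediate
15 | dibutylboron aldolate of 16 (O-dibutylboryl at C6) | CC#CCC/C(C)=C\[C@@H](OB(CCCC)CCCC)[C@H](C(C)C)C(=O)N1[C@@H](Cc2ccccc2)COC1=O | intermediate
16 | (4S)-4-benzyl-3-[(2S,3R,4Z)-3-hydroxy-5-methyl-2-(propan-2-yl)dec-4-en-8-ynoyl]oxazolidin-2-one | CC#CCC/C(C)=C\[C@@H](O)[C@H](C(C)C)C(=O)N1[C@@H](Cc2ccccc2)COC1=O | intermediate
17 | (2S,3R,4Z)-3-hydroxy-N-methoxy-N,5-dimethyl-2-(propan-2-yl)dec-4-en-8-ynamide | CC#CCC/C(C)=C\[C@@H](O)[C@H](C(C)C)C(=O)N(C)OC | intermediate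
18 | dilithium salt of the tetrahedral chloromethyl adduct of 17 (hemiaminal carbon unassigned) | CC#CCC/C(C)=C\[C@@H](O[Li])[C@H](C(C)C)C(O[Li])(CCl)N(C)OC | intermediate
19 | (3S,4R,5Z)-1-chloro-4-hydroxy-6-methyl-3-(propan-2-yl)undec-5-en-9-yn-2-one | CC#CCC/C(C)=C\[C@@H](O)[C@H](C(C)C)C(=O)CCl | intermediate
20 | O-diethylboryl chelate of 19 | CC#CCC/C(C)=C\[C@@H](OB(CC)CC)[C@H](C(C)C)C(=O)CCl | intermediate
21 | (2R,3S,4R,5Z)-1-chloro-6-methyl-3-(propan-2-yl)undec-5-en-9-yne-2,4-diol | CC#CCC/C(C)=C\[C@@H](O)[C@H](C(C)C)[C@@H](O)CCl | intermediate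
22 | (3S,4R,5Z)-2,6-dimethyl-3-[(2R)-oxiran-2-yl]undec-5-en-9-yn-4-ol | CC#CCC/C(C)=C\[C@@H](O)[C@H](C(C)C)[C@@H]1CO1 | intermediate
23 | tert-butyl{[(3R,4R,5Z)-2,6-dimethyl-3-[(2R)-oxiran-2-yl]undec-5-en-9-yn-4-yl]oxy}dimethylsilane | CC#CCC/C(C)=C\[C@@H](O[Si](C)(C)C(C)(C)C)[C@H](C(C)C)[C@@H]1CO1 | intermediate
24 | O-diethylborinate of 25 | CCB(CC)O[C@H]1C/C(C)=C/CC/C(C)=C\[C@@H](O[Si](C)(C)C(C)(C)C)[C@@H]1C(C)C | intermediate
25 | (1S,3E,7Z,9R,10R)-9-[(tert-butyldimethylsilyl)oxy]-3,7-dimethyl-10-(propan-2-yl)cyclodeca-3,7-dien-1-ol | O[C@H]1C/C(C)=C/CC/C(C)=C\[C@@H](O[Si](C)(C)C(C)(C)C)[C@@H]1C(C)C | intermediate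
26 | 3,4,5-trimethoxybenzoyl chloride | COc1cc(cc(OC)c1OC)C(Cl)=O | starting material
27 | (1S,3E,7Z,9R,10R)-9-[(tert-butyldimethylsilyl)oxy]-3,7-dimethyl-10-(propan-2-yl)cyclodeca-3,7-dien-1-yl 3,4,5-trimethoxybenzoate | COc1cc(C(=O)O[C@H]2C/C(C)=C/CC/C(C)=C\[C@@H](O[Si](C)(C)C(C)(C)C)[C@@H]2C(C)C)cc(OC)c1OC | intermediate
28 | (1S,3E,7Z,9R,10S)-9-hydroxy-3,7-dimethyl-10-(propan-2-yl)cyclodeca-3,7-dien-1-yl 3,4,5-trimethoxybenzoate | COc1cc(C(=O)O[C@H]2C/C(C)=C/CC/C(C)=C\[C@@H](O)[C@@H]2C(C)C)cc(OC)c1OC | intermediate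
29 | CNP0260213.6, (1(10)E,4S,5R,6S,7S,8S)-4,5-epoxy-6-hydroxygermacr-1(10)-en-8-yl 3,4,5-trimethoxybenzoate | COc1cc(C(=O)O[C@H]2C/C(C)=C/CC[C@]3(C)O[C@@H]3[C@@H](O)[C@@H]2C(C)C)cc(OC)c1OC | target

**Step count**

Total: 16 steps. Longest linear sequence: 15 steps (steps 1–5 and 7–16, from hexa-1,5-diyne); step 6 is the one-step side branch.

**Steps most likely to fail**

Step 13. The ring closure may fail through oligomerisation, through closure at C1 instead of C10 (nine-membered ring with an exocyclic alkene), or through isomerisation of the oxirane before coupling. The fallback closes the same ring at C1–C2 by an intramolecular B-alkyl Suzuki–Miyaura coupling, with C9–C10 made beforehand by known open-chain chemistry. It sets out from 13 and comes back at 25. Commercial (2Z)-3-methylpent-2-en-4-yn-1-ol F1 is semihydrogenated (H2, Pd/CaCO3 poisoned with Pb(OAc)2, quinoline) to (2Z)-3-methylpenta-2,4-dien-1-ol F2, which MnO2 oxidises to (2Z)-3-methylpenta-2,4-dienal F3. The operations of steps 7 to 12, run on 13 and F3, should give in turn the aldol adduct F4, the Weinreb amide F5, the chloromethyl ketone F6, the syn chlorohydrin diol F7, the epoxy alcohol F8 and the silyl ether F9. LiC≡CH·H2NCH2CH2NH2 in DMSO opens the oxirane of F9 at C9 to give the homopropargylic alcohol F10. Negishi carboalumination (Me3Al, Cp2ZrCl2, CH2Cl2; then I2) converts the terminal alkyne into the (E)-iodoalkene F11, with the methyl group on C10. 9-BBN-H (2.2 equiv, THF) adds to the terminal vinyl group at C2 and caps the hydroxyl, giving the bis-borane F12. This is added slowly to Pd(dppf)Cl2, AsPh3 and Cs2CO3 in DMF/THF/H2O; the C1–C2 bond forms with retention of the E geometry, and aqueous work-up frees 25.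

Step 16. Oxygen may be delivered to the wrong face (the cis epoxy alcohol) if the ring reacts through the conformer with the hydroxyl eclipsing the alkene, and the Lewis acid may trigger transannular reaction of the product. The fallback sets C4 and C5 on the open chain, where 1,3-allylic strain reliably steers a peracid threo and no second alkene is present, and carries the hindered oxirane through the ring closure. It sets out from 22 and comes back at 29. mCPBA with NaHCO3 in CH2Cl2 at 0 °C epoxidises the single alkene of 22 on the hydroxyl side of the H-eclipsed conformer to give the bis-epoxy alcohol F13. TBSOTf and 2,6-lutidine at −78 °C give the silyl ether F14. The conditions of step 13, which should leave the trisubstituted oxirane untouched because only monosubstituted oxiranes are opened by the nickel catalyst, give the macrocyclic epoxy alcohol F15. Acylation as in step 14 gives the ester F16, and Bu4NF/AcOH removes the silyl group to give 29.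

Step 9. The carbenoid may decompose faster than it adds to the hindered, alkoxide-bearing amide, or the adduct may collapse early and take up a second equivalent. The fallback builds C9 as a methyl ketone and chlorinates its kinetic enol ether. It sets out from 17 and comes back at 19. MeMgBr (THF, 0 °C) converts 17 into the methyl ketone F17. LiN(i-Pr)2 with Me3SiCl present (THF, −78 °C) silylates the hydroxyl and traps the kinetic enolate on the methyl side as the bis-silyl compound F18. N-Chlorosuccinimide (THF, −78 to 0 °C) chlorinates the enol ether to the O-silylated chloromethyl ketone F19, and citric acid in MeOH removes the silyl ether to give 19.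

Further compounds
F1 | step 13 | (2Z)-3-methylpent-2-en-4-yn-1-ol | C#C/C(C)=C\CO
F2 | step 13 | (2Z)-3-methylpenta-2,4-dien-1-ol | C=C/C(C)=C\CO
F3 | step 13 | (2Z)-3-methylpenta-2,4-dienal | C=C/C(C)=C\C=O
F4 | step 13 | (4S)-4-benzyl-3-[(2S,3R,4Z)-3-hydroxy-5-methyl-2-(propan-2-yl)hepta-4,6-dienoyl]oxazolidin-2-one | C=C/C(C)=C\[C@@H](O)[C@H](C(C)C)C(=O)N1[C@@H](Cc2ccccc2)COC1=O
F5 | step 13 | (2S,3R,4Z)-3-hydroxy-N-methoxy-N,5-dimethyl-2-(propan-2-yl)hepta-4,6-dienamide | C=C/C(C)=C\[C@@H](O)[C@H](C(C)C)C(=O)N(C)OC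
F6 | step 13 | (3S,4R,5Z)-1-chloro-4-hydroxy-6-methyl-3-(propan-2-yl)octa-5,7-dien-2-one | C=C/C(C)=C\[C@@H](O)[C@H](C(C)C)C(=O)CCl
F7 | step 13 | (2R,3S,4R,5Z)-1-chloro-6-methyl-3-(propan-2-yl)octa-5,7-diene-2,4-diol | C=C/C(C)=C\[C@@H](O)[C@H](C(C)C)[C@@H](O)CCl
F8 | step 13 | (3S,4R,5Z)-2,6-dimethyl-3-[(2R)-oxiran-2-yl]octa-5,7-dien-4-ol | C=C/C(C)=C\[C@@H](O)[C@H](C(C)C)[C@@H]1CO1
F9 | step 13 | tert-butyl{[(3R,4R,5Z)-2,6-dimethyl-3-[(2R)-oxiran-2-yl]octa-5,7-dien-4-yl]oxy}dimethylsilane | C=C/C(C)=C\[C@@H](O[Si](C)(C)C(C)(C)C)[C@H](C(C)C)[C@@H]1CO1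
F10 | step 13 | (4S,5R,6R,7Z)-6-[(tert-butyldimethylsilyl)oxy]-8-methyl-5-(propan-2-yl)deca-7,9-dien-1-yn-4-ol | C=C/C(C)=C\[C@@H](O[Si](C)(C)C(C)(C)C)[C@H](C(C)C)[C@@H](O)CC#C
F11 | step 13 | (1E,4S,5R,6R,7Z)-6-[(tert-butyldimethylsilyl)oxy]-1-iodo-2,8-dimethyl-5-(propan-2-yl)deca-1,7,9-trien-4-ol | C=C/C(C)=C\[C@@H](O[Si](C)(C)C(C)(C)C)[C@H](C(C)C)[C@@H](O)C/C(C)=C/I
F12 | step 13 | bis-borane of F11 (9-borabicyclo[3.3.1]nonan-9-yl on C2 and on the C8 oxygen) | C(CB1C2CCCC1CCC2)/C(C)=C\[C@@H](O[Si](C)(C)C(C)(C)C)[C@H](C(C)C)[C@@H](OB1C2CCCC1CCC2)C/C(C)=C/I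
F13 | step 16 | (4S,5R)-4,5-epoxide of 22 (oxirane threo to the C6 hydroxyl) | CC#CCC[C@]1(C)O[C@@H]1[C@@H](O)[C@H](C(C)C)[C@@H]2CO2
F14 | step 16 | tert-butyldimethylsilyl ether of F13 | CC#CCC[C@]1(C)O[C@@H]1[C@@H](O[Si](C)(C)C(C)(C)C)[C@H](C(C)C)[C@@H]2CO2
F15 | step 16 | (1(10)E,4S,5R)-6-[(tert-butyldimethylsilyl)oxy]-4,5-epoxygermacr-1(10)-en-8-ol | O[C@H]1C/C(C)=C/CC[C@]2(C)O[C@@H]2[C@@H](O[Si](C)(C)C(C)(C)C)[C@@H]1C(C)C
F16 | step 16 | 3,4,5-trimethoxybenzoate of F15 (6-O-silyl ether of 29) | COc1cc(C(=O)O[C@H]2C/C(C)=C/CC[C@]3(C)O[C@@H]3[C@@H](O[Si](C)(C)C(C)(C)C)[C@@H]2C(C)C)cc(OC)c1OC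
F17 | step 9 | (3S,4R,5Z)-4-hydroxy-6-methyl-3-(propan-2-yl)undec-5-en-9-yn-2-one | CC#CCC/C(C)=C\[C@@H](O)[C@H](C(C)C)C(C)=O
F18 | step 9 | bis(trimethylsilyl) derivative of F17 (C6 silyl ether and terminal silyl enol ether) | CC#CCC/C(C)=C\[C@@H](O[Si](C)(C)C)[C@H](C(C)C)C(=C)O[Si](C)(C)C
F19 | step 9 | O-trimethylsilyl ether of 19 | CC#CCC/C(C)=C\[C@@H](O[Si](C)(C)C)[C@H](C(C)C)C(=O)CCl
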